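**Retrosynthetic overview**

1. Labels: ring A is the chlorinated arene that becomes the quinone, ring C is the cyclohexanone, and the side chain runs C1' (benzylic CH2), C2'=C3' (C3' carries the methyl), C4' (carbinol), C5' (CH2 on ring C). The hydroxyquinone is taken back to resorcinol 29 (Teuber oxidation), then to its silyl- and ketal-protected form 27.
2. Feature used: the C3' methyl is cis to C1' across C2'=C3', and C1' sits on the ring A carbon that lies between two phenolic oxygens. Joining the methyl carbon to the adjacent oxygen gives a seven-membered ring B (2,5-dihydro-1-benzoxepine: O, CH2, C3', C2', C1' and two ring A carbons) in which only this olefin geometry can exist.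
3. Key disconnections: allylic O–CH2 bond of ring B (hydride with zerovalent palladium, the tether carbon becoming the C3' methyl), C2'=C3' (ring-closing metathesis of 25), aryl O–CH2 (Williamson ether from phenol 24 and allylic bromide 16).
4. C3'–C4' comes from an asymmetric Morita–Baylis–Hillman reaction of ring C aldehyde 11. Ring C comes from an organocatalytic Michael/aldol annulation, allyl then methyl cuprate additions and a kinetic enolate methylation. The arene comes from orcinol by chlorination and directed ortho-allylation.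
5. Order of ring formation: ring C in step 1; ring A is bought as orcinol; ring B is closed in step 17 and opened again in step 18; the quinone is formed last.

Key step: step 17

Assumption: the mono-silylation in step 15 is drawn at the hydroxyl remote from chlorine, as expected on steric grounds; the other mono-silyl ether would serve equally, because both oxygens flank the C-allyl group and both are freed before the final oxidation.

**Route**

Step 1
Reactants: 1 propanal; 2 but-3-en-2-one
Product: 4 (4S)-4-methylcyclohex-2-en-1-one, via (2S)-2-methyl-5-oxohexanal 3 (not isolated)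
Conditions: (R)-α,α-diphenylprolinol methyl ether (5 mol%), ethyl 3,4-dihydroxybenzoate (20 mol%), neat, 4 °C; then 0.1 M aq. KOH, n-Bu4NOH (cat.), Et2O/THF, reflux
Reagents that add atoms: none
Why: Enamine-catalysed Michael addition places the vinyl ketone on the enamine face left open by the diphenyl(methoxy)methyl group of the (R)-catalyst, which should give the (S)-aldehyde, and intramolecular aldol condensation (Robinson annulation sequence) then closes ring C before the aldehyde centre can epimerise.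

Step 2
Reactants: 4 (4S)-4-methylcyclohex-2-en-1-one; 5 allylmagnesium bromide (CH2=CHCH2MgBr)
Product: 6 trimethyl{[(3R,4S)-4-methyl-3-(prop-2-en-1-yl)cyclohex-1-en-1-yl]oxy}silane
Conditions: CuBr·SMe2, LiCl, Me3SiCl, THF, −78 °C; Et3N, then aq. NaHCO3
Reagents that add atoms: chlorotrimethylsilane, C[Si](C)(C)Cl
Why: Silyl-chloride-accelerated conjugate addition of allylcopper delivers the allyl group anti to the C4 methyl and traps the enolate regiospecifically as its silyl enol ether, the new C3 centre being of no consequence because it becomes sp2 in step 3.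

Step 3
Reactants: 6 trimethyl{[(3R,4S)-4-methyl-3-(prop-2-en-1-yl)cyclohex-1-en-1-yl]oxy}silane
Product: 7 (4S)-4-methyl-3-(prop-2-en-1-yl)cyclohex-2-en-1-one
Conditions: 2-iodoxybenzoic acid (IBX), 4-methoxypyridine N-oxide, DMSO, rt
Reagents that add atoms: none
Why: IBX dehydrogenation of the silyl enol ether (a Saegusa-type oxidation that avoids palladium hydrides, so the allyl double bond is not drawn into conjugation) puts the new double bond at C2=C3 as fixed by the enol ether and leaves the C4 centre untouched.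

Step 4
Reactants: 7 (4S)-4-methyl-3-(prop-2-en-1-yl)cyclohex-2-en-1-one
Product: 9 (2R,3S,4S)-2,3,4-trimethyl-3-(prop-2-en-1-yl)cyclohexan-1-one, via lithium enolate 8 (not isolated)
Conditions: Me2CuLi (from MeLi and CuI), Et2O, −20 → 0 °C; then MeI (excess), DMPU/THF, 0 °C → rt, short reaction time
Reagents that add atoms: lithium dimethylcuprate, [Li+].C[Cu-]C; iodomethane, CI
Why: In this tandem conjugate addition–enolate alkylation the cuprate adds anti to the C4 methyl (held pseudo-axial by allylic strain with the C3 allyl group), setting the quaternary C3 with its methyl trans to the C4 methyl, and the enolate is then methylated by axial attack anti to the pseudo-axial allyl group, which sets C2 under kinetic control with its methyl cis to the C3 methyl and trans to the C4 methyl.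

Step 5
Reactants: 9 (2R,3S,4S)-2,3,4-trimethyl-3-(prop-2-en-1-yl)cyclohexan-1-one
Product: 10 (6R,7S,8S)-6,7,8-trimethyl-7-(prop-2-en-1-yl)-1,4-dioxaspiro[4.5]decane
Conditions: Me3SiOCH2CH2OSiMe3, Me3SiOTf (cat.), CH2Cl2, −78 → −20 °C; pyridine quench
Reagents that add atoms: 1,2-bis(trimethylsilyloxy)ethane, C[Si](C)(C)OCCO[Si](C)(C)C
Why: Noyori ketalisation runs at low temperature without protic acid, so the hindered ketone is masked without enolisation and the kinetically set C2 centre (which, being trans to the C4 methyl, cannot be assumed to be the more stable epimer) is kept.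

Step 6
Reactants: 10 (6R,7S,8S)-6,7,8-trimethyl-7-(prop-2-en-1-yl)-1,4-dioxaspiro[4.5]decane
Product: 11 2-[(6R,7S,8S)-6,7,8-trimethyl-1,4-dioxaspiro[4.5]decan-7-yl]acetaldehyde
Conditions: O3, CH2Cl2/MeOH, NaHCO3, −78 °C; then Me2S
Reagents that add atoms: ozone, [O-][O+]=O
Why: Ozonolysis with reductive work-up cleaves the only alkene to the aldehyde, the buffered medium sparing the dioxolane.

Step 7
Reactants: 11 2-[(6R,7S,8S)-6,7,8-trimethyl-1,4-dioxaspiro[4.5]decan-7-yl]acetaldehyde; 12 1,1,1,3,3,3-hexafluoropropan-2-yl prop-2-enoate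
Product: 13 1,1,1,3,3,3-hexafluoropropan-2-yl (3S)-3-hydroxy-2-methylidene-4-[(6R,7S,8S)-6,7,8-trimethyl-1,4-dioxaspiro[4.5]decan-7-yl]butanoate
Conditions: α-isocupreine (10 mol%), DMF, −55 °C
Reagents that add atoms: none
Why: In this Morita–Baylis–Hillman reaction the quinuclidine nitrogen adds to the activated acrylate and the phenolic hydroxyl of the catalyst organises the aldol and proton-transfer steps, so the C4' carbinol centre is set by the catalyst (the quinine-derived pseudo-enantiomer is chosen because the quinidine-derived β-isocupreidine gives the R series), the remote ring C centres having little influence.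

Step 8
Reactants: 13 the hexafluoroisopropyl (3S)-3-hydroxy-2-methylidene ester
Product: 14 1,1,1,3,3,3-hexafluoropropan-2-yl (3S)-3-{[tert-butyl(dimethyl)silyl]oxy}-2-methylidene-4-[(6R,7S,8S)-6,7,8-trimethyl-1,4-dioxaspiro[4.5]decan-7-yl]butanoate
Conditions: t-BuMe2SiOTf, 2,6-lutidine, CH2Cl2, −78 → 0 °C
Reagents that add atoms: tert-butyldimethylsilyl trifluoromethanesulfonate, CC(C)(C)[Si](C)(C)OS(=O)(=O)C(F)(F)F
Why: Silylation with the triflate and a hindered base protects the encumbered secondary alcohol without touching the ester or the dioxolane.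

Step 9
Reactants: 14 the silyl-protected hexafluoroisopropyl ester
Product: 15 (3S)-3-{[tert-butyl(dimethyl)silyl]oxy}-2-methylidene-4-[(6R,7S,8S)-6,7,8-trimethyl-1,4-dioxaspiro[4.5]decan-7-yl]butan-1-ol
Conditions: i-Bu2AlH (3 equiv), CH2Cl2, −78 °C; aq. potassium sodium tartrate
Reagents that add atoms: none
Why: 1,2-Reduction of the electron-poor 2-substituted acrylate ester with the aluminium hydride gives the primary allylic alcohol, the ester carbon becoming the future tether CH2.

Step 10
Reactants: 15 the primary allylic alcohol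
Product: 16 {[(2S)-3-(bromomethyl)-1-[(6R,7S,8S)-6,7,8-trimethyl-1,4-dioxaspiro[4.5]decan-7-yl]but-3-en-2-yl]oxy}(tert-butyl)dimethylsilane
Conditions: CBr4, PPh3, 2,6-lutidine, CH2Cl2, 0 °C
Reagents that add atoms: carbon tetrabromide, BrC(Br)(Br)Br
Why: Appel bromination converts the primary allylic alcohol into the bromide under buffered conditions that the dioxolane and silyl ether tolerate, direct and allylic displacement being degenerate for this 2-substituted allyl unit.

Step 11
Reactants: 17 5-methylbenzene-1,3-diol (orcinol)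
Product: 18 4-chloro-5-methylbenzene-1,3-diol
Conditions: SO2Cl2 (1.0 equiv), Et2O, 0 °C
Reagents that add atoms: sulfuryl chloride, O=S(=O)(Cl)Cl
Why: Electrophilic aromatic chlorination of the resorcinol should go mainly at C4, which is para to one hydroxyl and ortho to the other, and one equivalent at 0 °C limits dichlorination.

Step 12
Reactants: 18 4-chloro-5-methylbenzene-1,3-diol
Product: 19 2-chloro-1,5-bis(methoxymethoxy)-3-methylbenzene
Conditions: MeOCH2Cl, i-Pr2NEt, CH2Cl2, 0 °C → rt
Reagents that add atoms: chloromethyl methyl ether, COCCl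
Why: Acetal-type etherification of both phenols installs two directing groups for the ortho-metalation of step 13.

Step 13
Reactants: 19 2-chloro-1,5-bis(methoxymethoxy)-3-methylbenzene; 20 3-bromoprop-1-ene (allyl bromide)
Product: 22 1-chloro-2,4-bis(methoxymethoxy)-6-methyl-3-(prop-2-en-1-yl)benzene, via aryllithium 21 (not isolated)
Conditions: n-BuLi, THF, 0 °C; then CuBr·SMe2 (10 mol%), 20, −78 → 0 °C
Reagents that add atoms: none
Why: Directed ortho-metalation removes the hydrogen between the two methoxymethoxy groups, the most acidic on the ring, and copper-catalysed allylation of the aryllithium gives the C-allyl arene, the aryl chloride having no ortho hydrogen and so no route to an aryne.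

Step 14
Reactants: 22 1-chloro-2,4-bis(methoxymethoxy)-6-methyl-3-(prop-2-en-1-yl)benzene
Product: 23 4-chloro-5-methyl-2-(prop-2-en-1-yl)benzene-1,3-diol
Conditions: conc. HCl (cat.), MeOH, 50 °C
Reagents that add atoms: none
Why: Acid-catalysed acetal methanolysis frees both phenols under conditions too mild to cyclise the ortho-allyl phenol.

Step 15
Reactants: 23 4-chloro-5-methyl-2-(prop-2-en-1-yl)benzene-1,3-diol
Product: 24 6-chloro-5-methyl-2-(prop-2-en-1-yl)-3-{[tri(propan-2-yl)silyl]oxy}phenol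
Conditions: i-Pr3SiCl (1.0 equiv), imidazole, CH2Cl2, 0 °C
Reagents that add atoms: chlorotri(propan-2-yl)silane, CC(C)[Si](Cl)(C(C)C)C(C)C
Why: Silylation with the bulky chloride should take the hydroxyl that has only one ortho substituent in preference to the one between allyl and chlorine, leaving a single free phenol for step 16.

Step 16
Reactants: 24 the mono-silylated phenol; 16 the allylic bromide
Product: 25 tert-butyl{[(2S)-3-{[6-chloro-5-methyl-2-(prop-2-en-1-yl)-3-{[tri(propan-2-yl)silyl]oxy}phenoxy]methyl}-1-[(6R,7S,8S)-6,7,8-trimethyl-1,4-dioxaspiro[4.5]decan-7-yl]but-3-en-2-yl]oxy}dimethylsilane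
Conditions: K2CO3, n-Bu4NI (cat.), DMF, rt
Reagents that add atoms: none
Why: Williamson ether synthesis joins the phenoxide to the primary allylic bromide, and direct and allylic attack give the same ether because the allyl unit is 2-substituted.

Step 17
Reactants: 25 the C-allyl aryl 2-methylideneallyl ether
Product: 26 tert-butyl{[(1S)-1-[9-chloro-8-methyl-6-{[tri(propan-2-yl)silyl]oxy}-2,5-dihydro-1-benzoxepin-3-yl]-2-[(6R,7S,8S)-6,7,8-trimethyl-1,4-dioxaspiro[4.5]decan-7-yl]ethyl]oxy}dimethylsilane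
Conditions: second-generation Grubbs catalyst, RuCl2(=CHPh)(PCy3)(H2IMes) (10 mol%), 1,4-benzoquinone (20 mol%), toluene (0.005 M), 80 °C
Reagents that add atoms: none
Why: The ruthenium benzylidene first exchanges onto the monosubstituted alkene of the aryl allyl group, the new alkylidene adds to the tethered 1,1-disubstituted alkene, and cycloreversion of the ruthenacyclobutane forms the C2'=C3' bond and releases ethene. The closest known reaction is ring-closing metathesis of 2-allylphenyl allyl ethers to 2,5-dihydro-1-benzoxepines. Ring B (seven-membered) is closed by alkene–alkene metathesis with the new double bond inside the ring. No stereocentre is created; the ring can only hold a cis-in-ring double bond, so C1' and the O–CH2 carbon end up cis across C2'=C3', which is the E geometry once that carbon has become the methyl. The step needs cyclisation to beat oligomerisation and migration of the allyl double bond: the ortho relation of the two alkenes and high dilution secure the first, and benzoquinone, which scavenges ruthenium hydrides, the second.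

Step 18
Reactants: 26 the 2,5-dihydro-1-benzoxepine
Product: 27 6-chloro-2-[(2E,4S)-4-{[tert-butyl(dimethyl)silyl]oxy}-3-methyl-5-[(6R,7S,8S)-6,7,8-trimethyl-1,4-dioxaspiro[4.5]decan-7-yl]pent-2-en-1-yl]-5-methyl-3-{[tri(propan-2-yl)silyl]oxy}phenol
Conditions: Pd(PPh3)4 (10 mol%), LiBHEt3 (3 equiv), THF, 0 °C → rt
Reagents that add atoms: none
Why: Zerovalent palladium ionises the allylic aryl ether to a π-allyl palladium phenoxide and hydride from the borohydride attacks the unsubstituted CH2 terminus (Tsuji–Trost-type hydrogenolysis of an allyl aryl ether), turning the tether carbon into the C3' methyl with the ring-derived geometry retained, provided that hydride capture is faster than syn–anti exchange or re-closure by the phenoxide.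

Step 19
Reactants: 27 the bis-silylated E-alkene
Product: 28 4-chloro-2-[(2E,4S)-4-hydroxy-3-methyl-5-[(6R,7S,8S)-6,7,8-trimethyl-1,4-dioxaspiro[4.5]decan-7-yl]pent-2-en-1-yl]-5-methylbenzene-1,3-diol
Conditions: n-Bu4NF (3 equiv), THF (degassed), 0 °C → rt
Reagents that add atoms: none
Why: Fluoride-induced desilylation removes the aryl and the alkyl silyl ether in one operation while the dioxolane still protects the epimerisable ketone from the basic medium.

Step 20
Reactants: 28 the ketal-protected triol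
Product: 29 (2R,3S,4S)-3-[(2S,3E)-5-(3-chloro-2,6-dihydroxy-4-methylphenyl)-2-hydroxy-3-methylpent-3-en-1-yl]-2,3,4-trimethylcyclohexan-1-one
Conditions: 1 M aq. HCl/THF (1:4), 0 °C → rt, stopped at full conversion
Reagents that add atoms: water, O
Why: Acetal hydrolysis of the strained, hindered dioxolane should proceed in dilute acid at low temperature, below the threshold for enolisation at C2, ionisation of the allylic alcohol or cyclisation of a phenol onto the alkene.

Step 21
Reactants: 29 the resorcinol ketone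
Product: 30 2-chloro-5-hydroxy-6-[(2E,4S)-4-hydroxy-3-methyl-5-[(1S,2R,6S)-1,2,6-trimethyl-3-oxocyclohexyl]pent-2-en-1-yl]-3-methylcyclohexa-2,5-diene-1,4-dione
Conditions: (KSO3)2NO (2.5 equiv), KH2PO4 buffer (pH 6), acetone/H2O, rt
Reagents that add atoms: potassium nitrosodisulfonate, [K+].[K+].[O]N(S(=O)(=O)[O-])S(=O)(=O)[O-]
Why: In this Teuber oxidation the nitrosodisulfonate radical abstracts the phenolic hydrogen and a second equivalent oxygenates the only unsubstituted ring position, which is para to the chlorine-flanked hydroxyl, so the para-quinone forms with the other hydroxyl kept as the 2-hydroxyquinone and the nearly neutral buffer spares the C2 centre.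

**Compound list**

1 | propanal | CCC=O | starting material
2 | but-3-en-2-one (methyl vinyl ketone) | CC(=O)C=C | starting material
3 | (2S)-2-methyl-5-oxohexanal | O=C[C@@H](C)CCC(C)=O | intermediate
4 | (4S)-4-methylcyclohex-2-en-1-one | C[C@H]1CCC(=O)C=C1 | intermediate
5 | allylmagnesium bromide | C=CC[Mg]Br | starting material
6 | trimethyl{[(3R,4S)-4-methyl-3-(prop-2-en-1-yl)cyclohex-1-en-1-yl]oxy}silane | C[Si](C)(C)OC1=C[C@H](CC=C)[C@@H](C)CC1 | intermediate
7 | (4S)-4-methyl-3-(prop-2-en-1-yl)cyclohex-2-en-1-one | C=CCC1=CC(=O)CC[C@@H]1C | intermediate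
8 | lithium (3S,4S)-3,4-dimethyl-3-(prop-2-en-1-yl)cyclohex-1-en-1-olate | [Li]OC1=C[C@@](C)(CC=C)[C@@H](C)CC1 | intermediate
9 | (2R,3S,4S)-2,3,4-trimethyl-3-(prop-2-en-1-yl)cyclohexan-1-one | C=CC[C@@]1(C)[C@@H](C)CCC(=O)[C@@H]1C | intermediate
10 | (6R,7S,8S)-6,7,8-trimethyl-7-(prop-2-en-1-yl)-1,4-dioxaspiro[4.5]decane | C=CC[C@@]1(C)[C@@H](C)CCC2(OCCO2)[C@@H]1C | intermediate
11 | 2-[(6R,7S,8S)-6,7,8-trimethyl-1,4-dioxaspiro[4.5]decan-7-yl]acetaldehyde | O=CC[C@@]1(C)[C@@H](C)CCC2(OCCO2)[C@@H]1C | intermediate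
12 | 1,1,1,3,3,3-hexafluoropropan-2-yl prop-2-enoate | C=CC(=O)OC(C(F)(F)F)C(F)(F)F | starting material
13 | 1,1,1,3,3,3-hexafluoropropan-2-yl (3S)-3-hydroxy-2-methylidene-4-[(6R,7S,8S)-6,7,8-trimethyl-1,4-dioxaspiro[4.5]decan-7-yl]butanoate | C=C(C(=O)OC(C(F)(F)F)C(F)(F)F)[C@@H](O)C[C@@]1(C)[C@@H](C)CCC2(OCCO2)[C@@H]1C | intermediate
14 | 1,1,1,3,3,3-hexafluoropropan-2-yl (3S)-3-{[tert-butyl(dimethyl)silyl]oxy}-2-methylidene-4-[(6R,7S,8S)-6,7,8-trimethyl-1,4-dioxaspiro[4.5]decan-7-yl]butanoate | C=C(C(=O)OC(C(F)(F)F)C(F)(F)F)[C@@H](O[Si](C)(C)C(C)(C)C)C[C@@]1(C)[C@@H](C)CCC2(OCCO2)[C@@H]1C | intermediate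
15 | (3S)-3-{[tert-butyl(dimethyl)silyl]oxy}-2-methylidene-4-[(6R,7S,8S)-6,7,8-trimethyl-1,4-dioxaspiro[4.5]decan-7-yl]butan-1-ol | C=C(CO)[C@@H](O[Si](C)(C)C(C)(C)C)C[C@@]1(C)[C@@H](C)CCC2(OCCO2)[C@@H]1C | intermediate
16 | {[(2S)-3-(bromomethyl)-1-[(6R,7S,8S)-6,7,8-trimethyl-1,4-dioxaspiro[4.5]decan-7-yl]but-3-en-2-yl]oxy}(tert-butyl)dimethylsilane | C=C(CBr)[C@@H](O[Si](C)(C)C(C)(C)C)C[C@@]1(C)[C@@H](C)CCC2(OCCO2)[C@@H]1C | intermediate
17 | 5-methylbenzene-1,3-diol (orcinol) | Cc1cc(O)cc(O)c1 | starting material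
18 | 4-chloro-5-methylbenzene-1,3-diol | Cc1cc(O)cc(O)c1Cl | intermediate
19 | 2-chloro-1,5-bis(methoxymethoxy)-3-methylbenzene | Cc1cc(OCOC)cc(OCOC)c1Cl | intermediate
20 | 3-bromoprop-1-ene (allyl bromide) | C=CCBr | starting material
21 | [3-chloro-2,6-bis(methoxymethoxy)-4-methylphenyl]lithium | [Li]c1c(OCOC)cc(C)c(Cl)c1OCOC | intermediate
22 | 1-chloro-2,4-bis(methoxymethoxy)-6-methyl-3-(prop-2-en-1-yl)benzene | Cc1cc(OCOC)c(CC=C)c(OCOC)c1Cl | intermediate
23 | 4-chloro-5-methyl-2-(prop-2-en-1-yl)benzene-1,3-diol | Cc1cc(O)c(CC=C)c(O)c1Cl | intermediate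
24 | 6-chloro-5-methyl-2-(prop-2-en-1-yl)-3-{[tri(propan-2-yl)silyl]oxy}phenol | Cc1cc(O[Si](C(C)C)(C(C)C)C(C)C)c(CC=C)c(O)c1Cl | intermediate
25 | tert-butyl{[(2S)-3-{[6-chloro-5-methyl-2-(prop-2-en-1-yl)-3-{[tri(propan-2-yl)silyl]oxy}phenoxy]methyl}-1-[(6R,7S,8S)-6,7,8-trimethyl-1,4-dioxaspiro[4.5]decan-7-yl]but-3-en-2-yl]oxy}dimethylsilane | Cc1cc(O[Si](C(C)C)(C(C)C)C(C)C)c(CC=C)c(OCC(=C)[C@@H](O[Si](C)(C)C(C)(C)C)C[C@@]2(C)[C@@H](C)CCC3(OCCO3)[C@@H]2C)c1Cl | intermediate
26 | tert-butyl{[(1S)-1-[9-chloro-8-methyl-6-{[tri(propan-2-yl)silyl]oxy}-2,5-dihydro-1-benzoxepin-3-yl]-2-[(6R,7S,8S)-6,7,8-trimethyl-1,4-dioxaspiro[4.5]decan-7-yl]ethyl]oxy}dimethylsilane | Cc1cc(O[Si](C(C)C)(C(C)C)C(C)C)c2c(c1Cl)OCC(=CC2)[C@@H](O[Si](C)(C)C(C)(C)C)C[C@@]3(C)[C@@H](C)CCC4(OCCO4)[C@@H]3C | intermediate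
27 | 6-chloro-2-[(2E,4S)-4-{[tert-butyl(dimethyl)silyl]oxy}-3-methyl-5-[(6R,7S,8S)-6,7,8-trimethyl-1,4-dioxaspiro[4.5]decan-7-yl]pent-2-en-1-yl]-5-methyl-3-{[tri(propan-2-yl)silyl]oxy}phenol | Cc1cc(O[Si](C(C)C)(C(C)C)C(C)C)c(C/C=C(\C)[C@@H](O[Si](C)(C)C(C)(C)C)C[C@@]2(C)[C@@H](C)CCC3(OCCO3)[C@@H]2C)c(O)c1Cl | intermediate
28 | 4-chloro-2-[(2E,4S)-4-hydroxy-3-methyl-5-[(6R,7S,8S)-6,7,8-trimethyl-1,4-dioxaspiro[4.5]decan-7-yl]pent-2-en-1-yl]-5-methylbenzene-1,3-diol | Cc1cc(O)c(C/C=C(\C)[C@@H](O)C[C@@]2(C)[C@@H](C)CCC3(OCCO3)[C@@H]2C)c(O)c1Cl | intermediate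
29 | (2R,3S,4S)-3-[(2S,3E)-5-(3-chloro-2,6-dihydroxy-4-methylphenyl)-2-hydroxy-3-methylpent-3-en-1-yl]-2,3,4-trimethylcyclohexan-1-one | Cc1cc(O)c(C/C=C(\C)[C@@H](O)C[C@@]2(C)[C@@H](C)CCC(=O)[C@@H]2C)c(O)c1Cl | intermediate
30 | 2-chloro-5-hydroxy-6-[(2E,4S)-4-hydroxy-3-methyl-5-[(1S,2R,6S)-1,2,6-trimethyl-3-oxocyclohexyl]pent-2-en-1-yl]-3-methylcyclohexa-2,5-diene-1,4-dione | CC1=C(Cl)C(=O)C(C/C=C(\C)[C@@H](O)C[C@@]2(C)[C@@H](C)CCC(=O)[C@@H]2C)=C(O)C1=O | target

**Step count and risks**

Total step count: 21. Longest linear sequence: 16 steps (steps 1 to 10, then 16 to 21); the arene branch (steps 11 to 15) has 5 steps.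

Steps most likely to fail:

Step 18 (opening of ring B). Hydride may be delivered to the substituted allyl terminus, giving the transposed 1,1-disubstituted alkene. The π-allyl palladium intermediate may lose its geometry by syn–anti exchange, or the phenoxide may re-close onto the other terminus to a five-membered ring faster than reduction. The fallback avoids any π-allyl intermediate and builds the E-alkene by olefination. It sets out from 16 and 19 and comes back at 29. LiBHEt3 without palladium displaces bromide from 16 to give the isopropenyl silyl ether F1. Ozonolysis (O3, then Me2S) gives the α-silyloxy methyl ketone F2. Horner–Wadsworth–Emmons olefination with triethyl phosphonoacetate and NaH in THF should give mainly the E-enoate F3, the branched substituent lying trans to the ester. Reduction with i-Bu2AlH gives the allylic alcohol F4, and CBr4/PPh3 gives the E-allylic bromide F5. Aryllithium 21, made from 19 with n-BuLi, is alkylated by F5 with catalytic CuBr·SMe2 to give the bis(methoxymethyl) ether F6. HCl in MeOH/THF then removes both acetal groups, the silyl ether and the dioxolane to give 29.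

Step 7 (Morita–Baylis–Hillman reaction). Addition to the aldehyde, whose CH2 is attached to a quaternary carbon, may be slow, the facial selectivity may be poor, and a second aldehyde molecule may be consumed in a dioxanone by-product. The fallback sets the carbinol by reagent-controlled ketone reduction. It sets out from 11 and comes back at 15. 2,3-Dibromopropene and 4-methoxybenzyl alcohol (NaH, THF) give 2-bromoallyl 4-methoxybenzyl ether F7. Bromine–lithium exchange (t-BuLi, Et2O, −78 °C) gives the vinyllithium F8, which adds to 11 to give the carbinol mixture F9. Dess–Martin periodinane gives the enone F10. Reduction with (R)-2-methyl-CBS-oxazaborolidine and BH3·SMe2 should give the (S)-allylic alcohol F11, the alkenyl group acting as the large substituent. Silylation (t-BuMe2SiOTf, 2,6-lutidine) gives F12, and DDQ in wet CH2Cl2 removes the 4-methoxybenzyl group to give 15.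

Step 17 (ring-closing metathesis). The ruthenium alkylidene formed at the aryl allyl group may fail to engage the 1,1-disubstituted alkene, which carries a bulky silyloxy branch, so that dimerisation through the allyl group or migration of its double bond takes over. The fallback closes ring B on a flatter, electron-poor enone and sets C4' afterwards. It sets out from 25 and comes back at 26. HF·pyridine in THF/pyridine removes the alkyl silyl ether but should leave the aryl silyl ether, giving the alcohol F13. Dess–Martin periodinane gives the enone F14. Ring-closing metathesis with the second-generation Hoveyda–Grubbs catalyst, RuCl2(=CH-C6H4-2-O-i-Pr)(H2IMes), in toluene at 80 °C gives the benzoxepinyl ketone F15. Reduction with (R)-2-methyl-CBS-oxazaborolidine and catecholborane should give the (S)-alcohol F16, and t-BuMe2SiOTf/2,6-lutidine returns 26.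

Further compounds
F1 | step 18 | tert-butyl(dimethyl){[(2S)-3-methyl-1-[(6R,7S,8S)-6,7,8-trimethyl-1,4-dioxaspiro[4.5]decan-7-yl]but-3-en-2-yl]oxy}silane | C=C(C)[C@@H](O[Si](C)(C)C(C)(C)C)C[C@@]1(C)[C@@H](C)CCC2(OCCO2)[C@@H]1C
F2 | step 18 | (3S)-3-{[tert-butyl(dimethyl)silyl]oxy}-4-[(6R,7S,8S)-6,7,8-trimethyl-1,4-dioxaspiro[4.5]decan-7-yl]butan-2-one | CC(=O)[C@@H](O[Si](C)(C)C(C)(C)C)C[C@@]1(C)[C@@H](C)CCC2(OCCO2)[C@@H]1C
F3 | step 18 | ethyl (2E,4S)-4-{[tert-butyl(dimethyl)silyl]oxy}-3-methyl-5-[(6R,7S,8S)-6,7,8-trimethyl-1,4-dioxaspiro[4.5]decan-7-yl]pent-2-enoate | CCOC(=O)/C=C(\C)[C@@H](O[Si](C)(C)C(C)(C)C)C[C@@]1(C)[C@@H](C)CCC2(OCCO2)[C@@H]1C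
F4 | step 18 | (2E,4S)-4-{[tert-butyl(dimethyl)silyl]oxy}-3-methyl-5-[(6R,7S,8S)-6,7,8-trimethyl-1,4-dioxaspiro[4.5]decan-7-yl]pent-2-en-1-ol | OC/C=C(\C)[C@@H](O[Si](C)(C)C(C)(C)C)C[C@@]1(C)[C@@H](C)CCC2(OCCO2)[C@@H]1C
F5 | step 18 | {[(2S,3E)-5-bromo-3-methyl-1-[(6R,7S,8S)-6,7,8-trimethyl-1,4-dioxaspiro[4.5]decan-7-yl]pent-3-en-2-yl]oxy}(tert-butyl)dimethylsilane | BrC/C=C(\C)[C@@H](O[Si](C)(C)C(C)(C)C)C[C@@]1(C)[C@@H](C)CCC2(OCCO2)[C@@H]1C
F6 | step 18 | tert-butyl{[(2S,3E)-5-[3-chloro-2,6-bis(methoxymethoxy)-4-methylphenyl]-3-methyl-1-[(6R,7S,8S)-6,7,8-trimethyl-1,4-dioxaspiro[4.5]decan-7-yl]pent-3-en-2-yl]oxy}dimethylsilane | Cc1cc(OCOC)c(C/C=C(\C)[C@@H](O[Si](C)(C)C(C)(C)C)C[C@@]2(C)[C@@H](C)CCC3(OCCO3)[C@@H]2C)c(OCOC)c1Cl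
F7 | step 7 | 1-{[(2-bromoprop-2-en-1-yl)oxy]methyl}-4-methoxybenzene | C=C(Br)COCc1ccc(OC)cc1
F8 | step 7 | {3-[(4-methoxyphenyl)methoxy]prop-1-en-2-yl}lithium | [Li]C(=C)COCc1ccc(OC)cc1
F9 | step 7 | 3-{[(4-methoxyphenyl)methoxy]methyl}-1-[(6R,7S,8S)-6,7,8-trimethyl-1,4-dioxaspiro[4.5]decan-7-yl]but-3-en-2-ol (both carbinol epimers) | C=C(COCc1ccc(OC)cc1)C(O)C[C@@]1(C)[C@@H](C)CCC2(OCCO2)[C@@H]1C
F10 | step 7 | 3-{[(4-methoxyphenyl)methoxy]methyl}-1-[(6R,7S,8S)-6,7,8-trimethyl-1,4-dioxaspiro[4.5]decan-7-yl]but-3-en-2-one | C=C(COCc1ccc(OC)cc1)C(=O)C[C@@]1(C)[C@@H](C)CCC2(OCCO2)[C@@H]1C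
F11 | step 7 | (2S)-3-{[(4-methoxyphenyl)methoxy]methyl}-1-[(6R,7S,8S)-6,7,8-trimethyl-1,4-dioxaspiro[4.5]decan-7-yl]but-3-en-2-ol | C=C(COCc1ccc(OC)cc1)[C@@H](O)C[C@@]1(C)[C@@H](C)CCC2(OCCO2)[C@@H]1C
F12 | step 7 | tert-butyl{[(2S)-3-{[(4-methoxyphenyl)methoxy]methyl}-1-[(6R,7S,8S)-6,7,8-trimethyl-1,4-dioxaspiro[4.5]decan-7-yl]but-3-en-2-yl]oxy}dimethylsilane | C=C(COCc1ccc(OC)cc1)[C@@H](O[Si](C)(C)C(C)(C)C)C[C@@]1(C)[C@@H](C)CCC2(OCCO2)[C@@H]1C
F13 | step 17 | (2S)-3-{[6-chloro-5-methyl-2-(prop-2-en-1-yl)-3-{[tri(propan-2-yl)silyl]oxy}phenoxy]methyl}-1-[(6R,7S,8S)-6,7,8-trimethyl-1,4-dioxaspiro[4.5]decan-7-yl]but-3-en-2-ol | Cc1cc(O[Si](C(C)C)(C(C)C)C(C)C)c(CC=C)c(OCC(=C)[C@@H](O)C[C@@]2(C)[C@@H](C)CCC3(OCCO3)[C@@H]2C)c1Cl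
F14 | step 17 | 3-{[6-chloro-5-methyl-2-(prop-2-en-1-yl)-3-{[tri(propan-2-yl)silyl]oxy}phenoxy]methyl}-1-[(6R,7S,8S)-6,7,8-trimethyl-1,4-dioxaspiro[4.5]decan-7-yl]but-3-en-2-one | Cc1cc(O[Si](C(C)C)(C(C)C)C(C)C)c(CC=C)c(OCC(=C)C(=O)C[C@@]2(C)[C@@H](C)CCC3(OCCO3)[C@@H]2C)c1Cl
F15 | step 17 | 1-[9-chloro-8-methyl-6-{[tri(propan-2-yl)silyl]oxy}-2,5-dihydro-1-benzoxepin-3-yl]-2-[(6R,7S,8S)-6,7,8-trimethyl-1,4-dioxaspiro[4.5]decan-7-yl]ethan-1-one | Cc1cc(O[Si](C(C)C)(C(C)C)C(C)C)c2c(c1Cl)OCC(=CC2)C(=O)C[C@@]3(C)[C@@H](C)CCC4(OCCO4)[C@@H]3C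
F16 | step 17 | (1S)-1-[9-chloro-8-methyl-6-{[tri(propan-2-yl)silyl]oxy}-2,5-dihydro-1-benzoxepin-3-yl]-2-[(6R,7S,8S)-6,7,8-trimethyl-1,4-dioxaspiro[4.5]decan-7-yl]ethan-1-ol | Cc1cc(O[Si](C(C)C)(C(C)C)C(C)C)c2c(c1Cl)OCC(=CC2)[C@@H](O)C[C@@]3(C)[C@@H](C)CCC4(OCCO4)[C@@H]3C
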